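**Retrosynthetic overview**

1. C16–C17 (last step): phosphoric-acid-catalysed kinetic-resolution chloroallylboration of aldehyde 20 with racemic α-chloroallylboronate 25 sets C16 and the (Z)-chloroalkene together (target chain numbered C1 = CH2= to C19 = CHCl).
2. C3–C4 and C9–C10: two phosphoric-acid-catalysed allylborations of α-methyl aldehydes 18 and 4 with allylB(pin) 5 set C4 and C10.
3. C7–C8: cross-metathesis of allyl lactone 7 with (R)-2-methylpent-4-en-1-ol 11 (C5 from organocatalytic α-allylation of propanal), then hydrogenation; C14–C15: Wittig opening of lactol 13 with an acetal ylide.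
4. C11 and C13: the first stereocentres, from organocatalytic desymmetrising methanolysis of meso anhydride 1.
5. Rings: the target has no ring besides the purchased phenyl group; the only ring made is a temporary δ-lactone (step 4), opened again in steps 7–8.

Assumption: the facial sense of each chiral catalyst after step 1 is taken from the accepted models (in particular (R)-TRIP giving Re-face allylboration); if a first run shows the opposite sense, the mirror-image catalyst is used.

**Route**

Step 1
Reactants: 1 cis-2,4-dimethylglutaric anhydride (meso-3,5-dimethyloxane-2,6-dione)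
Product: 2 (2R,4S)-5-methoxy-2,4-dimethyl-5-oxopentanoic acid
Conditions: MeOH (10 equiv), (DHQ)2AQN or (DHQD)2AQN (10 mol%, pseudo-enantiomer giving the 2R,4S acid), Et2O, −40 °C
Reagents that add atoms: methanol, CO
Why: Cinchona-alkaloid-catalysed desymmetrising alcoholysis of a meso anhydride (metal-free general-base catalysis) sends methanol to one of the two enantiotopic carbonyls, which fixes C11 and C13 in one step from an achiral substrate.

Step 2
Reactants: 2 (2R,4S)-5-methoxy-2,4-dimethyl-5-oxopentanoic acid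
Product: 3 methyl (2S,4R)-5-hydroxy-2,4-dimethylpentanoate
Conditions: BH3·SMe2 (1.2 equiv), THF, 0 °C to rt; MeOH quench
Reagents that add atoms: none
Why: Borane reduction of a carboxylic acid is chemoselective over the methyl ester and touches no stereocentre; 3 is oxidised at once to prevent lactonisation.

Step 3
Reactants: 3 methyl (2S,4R)-5-hydroxy-2,4-dimethylpentanoate
Product: 4 methyl (2S,4R)-2,4-dimethyl-5-oxopentanoate
Conditions: TEMPO (10 mol%), PhI(OAc)2 (1.1 equiv), CH2Cl2, rt
Reagents that add atoms: none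
Why: TEMPO/PhI(OAc)2 oxoammonium oxidation stops at the aldehyde under near-neutral conditions, so the α-methyl centre (C11) does not epimerise.

Step 4
Reactants: 4 methyl (2S,4R)-2,4-dimethyl-5-oxopentanoate; 5 allylboronic acid pinacol ester
Product: 7 (3S,5R,6R)-3,5-dimethyl-6-(prop-2-en-1-yl)oxan-2-one, via hydroxy ester 6 (not isolated)
Conditions: (R)-TRIP phosphoric acid [(R)-3,3'-bis(2,4,6-triisopropylphenyl)-1,1'-binaphthyl-2,2'-diyl hydrogen phosphate] (5 mol%), 5 (1.3 equiv), toluene, −30 °C; aq. NaHCO3; then p-TsOH·H2O (5 mol%), toluene, 50 °C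
Reagents that add atoms: none
Why: Chiral-phosphoric-acid-catalysed allylboration through a closed chair transition state delivers allyl to the Re face, setting C10 as R (catalyst control, matched with Felkin–Anh induction from C11), and acid-catalysed lactonisation then locks the new hydroxyl and the ester as a δ-lactone.

Step 5
Reactants: 8 propanal; 9 allyltrimethylsilane
Product: 11 (R)-2-methylpent-4-en-1-ol, via (R)-2-methylpent-4-enal 10 (not isolated)
Conditions: (2S,5S)-5-benzyl-2-tert-butyl-3-methylimidazolidin-4-one·TFA (20 mol%), 9 (2.5 equiv), (NH4)2Ce(NO3)6 (2 equiv), NaHCO3 (2 equiv), DME, −20 °C; then NaBH4, MeOH, 0 °C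
Reagents that add atoms: none
Why: SOMO-activated organocatalytic α-allylation: one-electron oxidation of the chiral enamine gives a radical cation whose open face is attacked by the allylsilane, setting C5 as R; NaBH4 reduction in the same flask prevents epimerisation of the α-methyl aldehyde.

Step 6
Reactants: 7 (3S,5R,6R)-3,5-dimethyl-6-(prop-2-en-1-yl)oxan-2-one; 11 (R)-2-methylpent-4-en-1-ol
Product: 12 (3S,5R,6R)-6-[(5R)-6-hydroxy-5-methylhex-2-en-1-yl]-3,5-dimethyloxan-2-one (E/Z mixture)
Conditions: 11 (3 equiv), second-generation Grubbs catalyst RuCl2(=CHPh)(H2IMes)(PCy3) (5 mol%), CH2Cl2, 40 °C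
Reagents that add atoms: none
Why: Olefin cross-metathesis of two terminal alkenes forms C7=C8 with loss of ethene; excess 11 drives 7 to the cross product, lactone and free hydroxyl are tolerated, and E/Z is irrelevant because step 9 saturates the bond.

Step 7
Reactants: 12 (3S,5R,6R)-6-[(5R)-6-hydroxy-5-methylhex-2-en-1-yl]-3,5-dimethyloxan-2-one
Product: 13 (3S,5R,6R)-6-[(5R)-6-hydroxy-5-methylhex-2-en-1-yl]-3,5-dimethyloxan-2-ol (anomer mixture)
Conditions: i-Bu2AlH (2.3 equiv), CH2Cl2, −78 °C; aq. potassium sodium tartrate (KNaC4H4O6)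
Reagents that add atoms: none
Why: Low-temperature i-Bu2AlH reduction of a δ-lactone stops at the lactol because the aluminium hemiacetal is stable at −78 °C; the extra equivalent is taken up by the free hydroxyl.

Step 8
Reactants: 13 (3S,5R,6R)-6-[(5R)-6-hydroxy-5-methylhex-2-en-1-yl]-3,5-dimethyloxan-2-ol; 14 (1,3-dioxolan-2-ylmethyl)triphenylphosphonium bromide
Product: 16 (2R,7R,8R,10S)-12-(1,3-dioxolan-2-yl)-2,8,10-trimethyldodeca-4,11-diene-1,7-diol (E/Z mixture), via phosphorus ylide 15 (not isolated)
Conditions: 14 (4 equiv), KOt-Bu (4 equiv), THF, 0 °C to rt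
Reagents that add atoms: none
Why: Wittig olefination of the lactol through its open hydroxy-aldehyde form adds C15 and C16 (already at the aldehyde oxidation level, masked as a dioxolane) and releases the C10 hydroxyl; the product alkene is not a Michael acceptor, so no oxa-Michael closure can occur.

Step 9
Reactants: 16 (2R,7R,8R,10S)-12-(1,3-dioxolan-2-yl)-2,8,10-trimethyldodeca-4,11-diene-1,7-diol
Product: 17 (2R,7R,8R,10R)-12-(1,3-dioxolan-2-yl)-2,8,10-trimethyldodecane-1,7-diol
Conditions: H2 (1 atm), 10% Pd/C, EtOAc, Et3N (1%), rt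
Reagents that add atoms: none
Why: Heterogeneous catalytic hydrogenation saturates both disubstituted alkenes before any alkene that must survive is present; a trace of Et3N protects the acetal.

Step 10
Reactants: 17 (2R,7R,8R,10R)-12-(1,3-dioxolan-2-yl)-2,8,10-trimethyldodecane-1,7-diol
Product: 18 (2R,7R,8R,10R)-12-(1,3-dioxolan-2-yl)-7-hydroxy-2,8,10-trimethyldodecanal
Conditions: TEMPO (10 mol%), PhI(OAc)2 (1.1 equiv), CH2Cl2, rt
Reagents that add atoms: none
Why: TEMPO/PhI(OAc)2 oxidises the primary alcohol selectively in the presence of the secondary C10 hydroxyl (steric selectivity of the oxoammonium salt) without epimerising C5.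

Step 11
Reactants: 18 (2R,7R,8R,10R)-12-(1,3-dioxolan-2-yl)-7-hydroxy-2,8,10-trimethyldodecanal; 5 allylboronic acid pinacol ester
Product: 19 (4R,5R,10R,11R,13R)-15-(1,3-dioxolan-2-yl)-5,11,13-trimethylpentadec-1-ene-4,10-diol
Conditions: (R)-TRIP phosphoric acid (5 mol%), 5 (1.5 equiv), toluene, −30 °C
Reagents that add atoms: none
Why: The same phosphoric-acid-catalysed allylboration (Re-face attack, chair transition state) sets C4 as R under catalyst control, matched with Felkin–Anh induction from C5; the acetal and the free hydroxyl are inert.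

Step 12
Reactants: 19 (4R,5R,10R,11R,13R)-15-(1,3-dioxolan-2-yl)-5,11,13-trimethylpentadec-1-ene-4,10-diol
Product: 20 (4R,6R,7R,12R,13R)-7,13-dihydroxy-4,6,12-trimethylhexadec-15-enal
Conditions: 2 M HCl/THF (1:4), rt
Reagents that add atoms: water, O
Why: Acid-catalysed acetal hydrolysis releases the C16 aldehyde; the homoallylic and secondary alcohols and the terminal alkene are stable to dilute acid at rt.

Step 13
Reactants: 21 (2-bromoprop-2-en-1-yl)benzene; 22 2-(dichloromethyl)-4,4,5,5-tetramethyl-1,3,2-dioxaborolane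
Product: 25 rac-2-(2-benzyl-1-chloroprop-2-en-1-yl)-4,4,5,5-tetramethyl-1,3,2-dioxaborolane, via Grignard reagent 23 (not isolated), via borate complex 24 (not isolated)
Conditions: Mg, THF, 40 °C; then 22, THF, −78 °C; ZnCl2 (0.6 equiv), −78 °C to rt
Reagents that add atoms: none
Why: Matteson-type homologation: the alkenyl Grignard reagent adds to boron and ZnCl2-assisted 1,2-migration of the alkenyl group displaces one chloride to give the α-chloroallylboronate; it is made racemic on purpose because step 14 resolves it.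

Step 14
Reactants: 20 (4R,6R,7R,12R,13R)-7,13-dihydroxy-4,6,12-trimethylhexadec-15-enal; 25 rac-2-(2-benzyl-1-chloroprop-2-en-1-yl)-4,4,5,5-tetramethyl-1,3,2-dioxaborolane
Product: 26 (4R,5R,10R,11R,13R,16R,18Z)-18-benzyl-19-chloro-5,11,13-trimethylnonadeca-1,18-diene-4,10,16-triol (target)
Conditions: (S)-TRIP phosphoric acid (10 mol%), rac-25 (2.5 equiv), 4 Å MS, toluene, −30 °C to 0 °C
Reagents that add atoms: none
Why: Proposed new method: chiral-phosphoric-acid-catalysed kinetic-resolution chloroallylboration, in which the acid hydrogen-bonds the boronate oxygen and the formyl C–H in a closed chair transition state that opens only the Si face of 20, and only (R)-25 can reach that face with chlorine axial (the arrangement α-chloro pinacol boronates demand, reinforced here by allylic 1,2-strain with the 2-benzyl group), so the C16–C17 bond, the 16R carbinol and the Z-chloroalkene (Cl cis to C17) form together while (S)-25 is left behind; the closest known reaction types are the phosphoric-acid-catalysed allylboration of aldehydes with allylB(pin) and the Z-selective uncatalysed (Hoffmann-type) addition of α-chloroallylboronates.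

**Compound list**

1 | cis-2,4-dimethylglutaric anhydride (meso-3,5-dimethyloxane-2,6-dione) | C[C@H]1C[C@@H](C)C(=O)OC1=O | starting material
2 | (2R,4S)-5-methoxy-2,4-dimethyl-5-oxopentanoic acid | OC(=O)[C@H](C)C[C@H](C)C(=O)OC | intermediate
3 | methyl (2S,4R)-5-hydroxy-2,4-dimethylpentanoate | OC[C@H](C)C[C@H](C)C(=O)OC | intermediate
4 | methyl (2S,4R)-2,4-dimethyl-5-oxopentanoate | O=C[C@H](C)C[C@H](C)C(=O)OC | intermediate
5 | allylboronic acid pinacol ester (4,4,5,5-tetramethyl-2-(prop-2-en-1-yl)-1,3,2-dioxaborolane) | C=CCB1OC(C)(C)C(C)(C)O1 | starting material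
6 | methyl (2S,4R,5R)-5-hydroxy-2,4-dimethyloct-7-enoate | C=CC[C@@H](O)[C@H](C)C[C@H](C)C(=O)OC | intermediate
7 | (3S,5R,6R)-3,5-dimethyl-6-(prop-2-en-1-yl)oxan-2-one | C=CC[C@H]1OC(=O)[C@@H](C)C[C@H]1C | intermediate
8 | propanal | CCC=O | starting material
9 | allyltrimethylsilane | C=CC[Si](C)(C)C | starting material
10 | (R)-2-methylpent-4-enal | O=C[C@H](C)CC=C | intermediate
11 | (R)-2-methylpent-4-en-1-ol | OC[C@H](C)CC=C | intermediate
12 | (3S,5R,6R)-6-[(5R)-6-hydroxy-5-methylhex-2-en-1-yl]-3,5-dimethyloxan-2-one (E/Z mixture) | OC[C@H](C)CC=CC[C@H]1OC(=O)[C@@H](C)C[C@H]1C | intermediate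
13 | (3S,5R,6R)-6-[(5R)-6-hydroxy-5-methylhex-2-en-1-yl]-3,5-dimethyloxan-2-ol (anomer and E/Z mixture) | OC[C@H](C)CC=CC[C@H]1OC(O)[C@@H](C)C[C@H]1C | intermediate
14 | (1,3-dioxolan-2-ylmethyl)triphenylphosphonium bromide | [Br-].C1COC(C[P+](c2ccccc2)(c2ccccc2)c2ccccc2)O1 | starting material
15 | (1,3-dioxolan-2-ylmethylidene)triphenylphosphorane | C1COC(C=P(c2ccccc2)(c2ccccc2)c2ccccc2)O1 | intermediate
16 | (2R,7R,8R,10S)-12-(1,3-dioxolan-2-yl)-2,8,10-trimethyldodeca-4,11-diene-1,7-diol (E/Z mixture) | OC[C@H](C)CC=CC[C@@H](O)[C@H](C)C[C@H](C)C=CC1OCCO1 | intermediate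
17 | (2R,7R,8R,10R)-12-(1,3-dioxolan-2-yl)-2,8,10-trimethyldodecane-1,7-diol | OC[C@H](C)CCCC[C@@H](O)[C@H](C)C[C@H](C)CCC1OCCO1 | intermediate
18 | (2R,7R,8R,10R)-12-(1,3-dioxolan-2-yl)-7-hydroxy-2,8,10-trimethyldodecanal | O=C[C@H](C)CCCC[C@@H](O)[C@H](C)C[C@H](C)CCC1OCCO1 | intermediate
19 | (4R,5R,10R,11R,13R)-15-(1,3-dioxolan-2-yl)-5,11,13-trimethylpentadec-1-ene-4,10-diol | C=CC[C@@H](O)[C@H](C)CCCC[C@@H](O)[C@H](C)C[C@H](C)CCC1OCCO1 | intermediate
20 | (4R,6R,7R,12R,13R)-7,13-dihydroxy-4,6,12-trimethylhexadec-15-enal | C=CC[C@@H](O)[C@H](C)CCCC[C@@H](O)[C@H](C)C[C@H](C)CCC=O | intermediate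
21 | (2-bromoprop-2-en-1-yl)benzene | C=C(Br)Cc1ccccc1 | starting material
22 | 2-(dichloromethyl)-4,4,5,5-tetramethyl-1,3,2-dioxaborolane | ClC(Cl)B1OC(C)(C)C(C)(C)O1 | starting material
23 | (3-phenylprop-1-en-2-yl)magnesium bromide | C=C([Mg]Br)Cc1ccccc1 | intermediate
24 | bromomagnesium (dichloromethyl)(3-phenylprop-1-en-2-yl)(pinacolato)borate | C=C(Cc1ccccc1)[B-]1(C(Cl)Cl)OC(C)(C)C(C)(C)O1.[Mg+]Br | intermediate
25 | rac-2-(2-benzyl-1-chloroprop-2-en-1-yl)-4,4,5,5-tetramethyl-1,3,2-dioxaborolane | C=C(Cc1ccccc1)C(Cl)B1OC(C)(C)C(C)(C)O1 | intermediate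
26 | (4R,5R,10R,11R,13R,16R,18Z)-18-benzyl-19-chloro-5,11,13-trimethylnonadeca-1,18-diene-4,10,16-triol (CNP0072706.1) | C=CC[C@@H](O)[C@H](C)CCCC[C@@H](O)[C@H](C)C[C@H](C)CC[C@@H](O)C/C(=C\Cl)Cc1ccccc1 | target

**Step count and risks**

Total steps: 14. Longest linear sequence: 12 (steps 1–4, 6–12 and 14).

Steps most likely to fail:

Step 14 (the proposed new step). The catalyst may not discriminate the enantiomers of 25 well enough, or uncatalysed addition may erode the selectivity at C16. The fallback replaces catalyst control by known reagent control; it sets out from 21 and 20 and comes back to the route at 26. Diisopropyl (dichloromethyl)boronate and threo-1,2-dicyclohexylethane-1,2-diol (enantiomer chosen to give the 1R chloride; both are equally available) give 2-(dichloromethyl)-trans-4,5-dicyclohexyl-1,3,2-dioxaborolane F1. Grignard reagent 23, made from 21 as in step 13, adds at −78 °C to give the bromomagnesium borate complex F2, and ZnCl2-promoted 1,2-migration (Matteson homologation, highly diastereoselective with this diol) gives 2-[(1R)-2-benzyl-1-chloroprop-2-en-1-yl]-trans-4,5-dicyclohexyl-1,3,2-dioxaborolane F3. F3 (1.5 equiv) adds to 20 without catalyst (toluene, rt) through the chlorine-axial chair (Hoffmann-type α-chloroallylboration), transferring the boron-bearing stereocentre to C16 and giving 26; the diol is recovered.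

Step 8. The acetal ylide is basic and used in excess on a lactol that carries two hydroxyls, so slow opening or epimerisation at C13 is possible. The fallback carries the two-carbon unit as a nitrile and unmasks it by reduction instead of hydrolysis; it sets out from 13 and comes back at 20. (Cyanomethylene)triphenylphosphorane (toluene, 60 °C; a stabilised ylide that needs no base) gives (4S,6R,7R,12R)-7,13-dihydroxy-4,6,12-trimethyltrideca-2,9-dienenitrile F4, which is hydrogenated at once (H2, 10% Pd/C, EtOAc) to (4R,6R,7R,12R)-7,13-dihydroxy-4,6,12-trimethyltridecanenitrile F5 so that oxa-Michael closure has no time to occur. TEMPO/PhI(OAc)2 gives (4R,6R,7R,12R)-7-hydroxy-4,6,12-trimethyl-13-oxotridecanenitrile F6, allylboration with 5 and (R)-TRIP as in step 11 gives (4R,6R,7R,12R,13R)-7,13-dihydroxy-4,6,12-trimethylhexadec-15-enenitrile F7, and i-Bu2AlH (3.3 equiv, CH2Cl2, −78 °C) followed by aqueous tartaric acid converts the nitrile into aldehyde 20.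

Step 5. Propanal is a small, volatile substrate outside the usual scope of the SOMO allylation, and the yield or ee of 11 may be low. The fallback uses known zirconium-catalysed asymmetric carboalumination instead of aminocatalysis; it sets out from no numbered compound (8 and 9 are replaced by commercial prop-2-en-1-ol) and comes back at 11. Prop-2-en-1-ol, Me3Al and bis(1-neomenthylindenyl)zirconium dichloride, (NMI)2ZrCl2 (5 mol%, the enantiomer that delivers methyl to the required face), in CH2Cl2 give the alkylalane dimethyl[(2S)-3-(dimethylalumanyloxy)-2-methylpropyl]alumane F8. In the same flask, palladium-catalysed cross-coupling with vinyl bromide (PdCl2(DPEphos), Zn(OTf)2, DMF) gives 11; lipase-catalysed acetylation upgrades the ee if needed.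

**Further compounds**

F1 | step 14 | 2-(dichloromethyl)-trans-4,5-dicyclohexyl-1,3,2-dioxaborolane (one enantiomer; configuration of the diol not encoded in the SMILES of F1–F3) | ClC(Cl)B1OC(C2CCCCC2)C(C2CCCCC2)O1
F2 | step 14 | bromomagnesium (dichloromethyl)(3-phenylprop-1-en-2-yl)(threo-1,2-dicyclohexylethane-1,2-diolato)borate | C=C(Cc1ccccc1)[B-]1(C(Cl)Cl)OC(C2CCCCC2)C(C2CCCCC2)O1.[Mg+]Br
F3 | step 14 | 2-[(1R)-2-benzyl-1-chloroprop-2-en-1-yl]-trans-4,5-dicyclohexyl-1,3,2-dioxaborolane | C=C(Cc1ccccc1)[C@H](Cl)B1OC(C2CCCCC2)C(C2CCCCC2)O1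
F4 | step 8 | (4S,6R,7R,12R)-7,13-dihydroxy-4,6,12-trimethyltrideca-2,9-dienenitrile (E/Z mixture) | OC[C@H](C)CC=CC[C@@H](O)[C@H](C)C[C@H](C)C=CC#N
F5 | step 8 | (4R,6R,7R,12R)-7,13-dihydroxy-4,6,12-trimethyltridecanenitrile | OC[C@H](C)CCCC[C@@H](O)[C@H](C)C[C@H](C)CCC#N
F6 | step 8 | (4R,6R,7R,12R)-7-hydroxy-4,6,12-trimethyl-13-oxotridecanenitrile | O=C[C@H](C)CCCC[C@@H](O)[C@H](C)C[C@H](C)CCC#N
F7 | step 8 | (4R,6R,7R,12R,13R)-7,13-dihydroxy-4,6,12-trimethylhexadec-15-enenitrile | C=CC[C@@H](O)[C@H](C)CCCC[C@@H](O)[C@H](C)C[C@H](C)CCC#N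
F8 | step 5 | dimethyl[(2S)-3-(dimethylalumanyloxy)-2-methylpropyl]alumane | C[Al](C)OC[C@H](C)C[Al](C)C
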